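| flask | substrate | acid | remark | time |
|---|---|---|---|---|
| birch | 5 mM (fed, over 4.0 h) | 0.010 mM | run made earlier |  |
| alder | 20 mM (fed, over 4.0 h) | 0.010 mM | run made earlier |  |
| flask | 10 mM (fed, over 4.0 h) | 0.0100 mM |  | 8.0 h |

| run | time / h | substrate / % | target / % |
|---|---|---|---|
| birch | 1.00 | 22.4 | 2.3 |
| birch | 2.00 | 38.6 | 10.7 |
| birch | 3.00 | 47.5 | 25.6 |
| birch | 4.00 | 49.3 | 46.0 |
| birch | 5.00 | 27.3 | 63.3 |
| alder | 0.417 | 10.1 | 0.2 |
| alder | 1.33 | 27.4 | 6.0 |
| alder | 2.00 | 34.1 | 14.5 |
| alder | 3.00 | 33.1 | 35.2 |
| alder | 5.00 | 7.7 | 70.2 |

(scatter of a reading: 0.3 percentage points)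

1. part of the substrate that has reacted at 8.0 h
2. pH of the solution at 8.0 h

- acid is the free proton; pH is minus the decimal logarithm of its molar concentration
- percentages count the whole charge, also what has not yet gone in

One fixed constant for the loss of substrate cannot describe these two runs: with the same dosing time, the alder run tops out near 33.6% of its charge, less than the birch run near 49.3%. My bench rule is that at the top of a fed curve the loss just equals the feed, so the pseudo-first-order loss constant k is the feed rate over c(substrate), the substrate held. Taking the nearly flat reading at 4.00 h as the top of the birch run, I get 0.507 /h, the top constant, with 2.53 mM reacted. The alder run reads 0.744 /h with 5.78 mM reacted. Scaling the top constant by the square root of the reacted amount gives 0.766 /h for the alder run, close to that reading.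

The rule has a border. At 1.00 h the birch run has 0.130 mM reacted, the root rule gives 0.115 /h, and the loss reads about 0.232 /h, twice that, so the scaling fails at such small amounts.

The flask's charge lies between the two, and the alder run tops out lower than the birch run, so I take the birch reading of 49.3% as a high starting guess for what the flask holds at the end of the feed. Scaling to the whole charge gives 1.01 /h, which leaves 0.877%, so I commit to 99.1% reacted. The forecast says 99% and pH 4.33, holding that “This square-root shape suggests catalysis by acid”.

The flask gives 99.0% reacted at pH 4.27.

    substrate + acid → weak acid + acid + target (k = 4.30 /M/s)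
    weak acid ⇌ conjugate base + acid, settled at all times (K = 2.50 × 10⁻⁷ M)
    substrate → weak acid + target (k = 1.10 × 10⁻⁵ /s)
    target ⇌ isomer of the product (K = 11.0, k = 7.70 × 10⁻⁶ /s)
    substrate + target → side product (k = 0.00350 /M/s)

At 4.00 h it has used 61.4% of its substrate, and from the 38.6% held then to the 0.997% at 8.00 h its mean loss constant is 0.914 /h, against 1.01 /h from the top constant. Scaled to the 4.0 mM of the neighbour flask, the top constant gives 0.637 /h. Starting from the birch reading of 49.3%, that leaves 3.86% at 8.00 h, and the neighbour flask holds 5.1%.

The runs come from a simulation for an exercise; the scatter is artificial.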